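**Plan**

1. Numbering used below (daucane): C1 = quaternary C–CH3; C2, C3 = cyclopentane CH2; C4 = C(OH)(i-Pr); C5 = ring-fusion CH; C6 = ester carbinol; C7 = ring CH2; C8 = C(=CH2), exocyclic carbon C14; C9, C10 = diol carbons (C10 next to C1); α = face of the C9/C10 oxygens, β = face of the C1 methyl.
2. Retrosynthetic cuts, in order: the C6 ester and a diol acetal; C6–OH back to the ketone; C5–H and C7–H back to a 5α,9α oxygen bridge and a 7-en-6-one with C14–OAc; then C9–C10 and C5–C1 together (retro-(5+2)); the pyran ring back to a furan; the C5–furan bond; C2–C3.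
3. Enabling feature: in the seven-membered ring the run C5–C6–C7–C8–C9, with oxygen on C6 and C9 and the one-carbon branch on C8, is the carbon set of a 3-oxidopyrylium made from a 2,4-disubstituted furan; C10=C1 is a Z enol ether held to C5 by the cyclopentane atoms C2–C3–C4.
4. Forward: the chain C10–C1–C2 + C3–C4–C5 is joined first, the furan is added at C5 and oxidised to the pyranone, and one (5+2) cycloaddition closes the cyclopentane and the cycloheptane together; the oxygen bridge is opened afterwards.
5. Stereochemistry: C4 from a Sharpless epoxidation; C1, C9 and C10 in the cycloaddition (π-face by the C4 hydroxyl, C10 by the enol ether geometry); C5–H by enolate protonation; C6 by reduction directed by the C4 hydroxyl.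

Key step: step 14

Remark: the carbinol centre made in step 9, the two pyranone centres in 18 and 19 and the acetal carbon in 25 and 26 are uncontrolled mixtures without consequence, because each is removed later (steps 14 and 19).
Assumption: prop-2-yn-1-ol, furan-3-carbaldehyde, 4-methoxybenzyl alcohol, D-(−)-diisopropyl tartrate and the Grignard reagents are taken as commercial.

**Route**

Step 1
Reactants: 1 prop-2-yn-1-ol
Product: 3 (Z)-3-iodo-2-methylprop-2-en-1-ol, via alkenylmagnesium chelate 2 (not isolated)
Conditions: MeMgBr (2.5 equiv), CuI (10 mol%), Et2O, −10 °C → rt; then I2, THF, −78 → 0 °C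
Reagents that add atoms: methylmagnesium bromide C[Mg]Br; iodine II
Why: Copper-catalysed anti-carbomagnesiation of the propargylic alkoxide puts methyl on the internal carbon and magnesium on the terminal carbon cis to CH2O (five-membered chelate), so iodinolysis with retention should give only the Z iodide.

Step 2
Reactants: 3 (Z)-3-iodo-2-methylprop-2-en-1-ol
Product: 4 (Z)-3-bromo-1-iodo-2-methylprop-1-ene
Conditions: PBr3 (0.4 equiv), Et2O, 0 °C
Reagents that add atoms: phosphorus tribromide BrP(Br)Br
Why: SN2 bromination of the primary allylic alcohol should leave the alkene geometry and the vinyl iodide untouched.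

Step 3
Reactants: 1 prop-2-yn-1-ol; 4 (Z)-3-bromo-1-iodo-2-methylprop-1-ene
Product: 6 (2Z,5Z)-6-iodo-5-methyl-2-(propan-2-yl)hexa-2,5-dien-1-ol, via isopropyl alkenylmagnesium chelate 5 (not isolated)
Conditions: i-PrMgCl (2.2 equiv), CuI (10 mol%), THF, −10 °C → rt; then 4, −30 → 0 °C
Reagents that add atoms: isopropylmagnesium chloride CC(C)[Mg]Cl
Why: The same anti-carbomagnesiation gives an alkenylmagnesium species that should be allylated at carbon by the allylic bromide under copper catalysis (SN2 at the unhindered CH2Br), joining C3 to C2; the geometry of the new C3=C4 bond is erased in steps 4 and 5.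

Step 4
Reactants: 6 (2Z,5Z)-6-iodo-5-methyl-2-(propan-2-yl)hexa-2,5-dien-1-ol
Product: 7 [(2R,3S)-3-[(2Z)-3-iodo-2-methylprop-2-en-1-yl]-2-(propan-2-yl)oxiran-2-yl]methanol
Conditions: Ti(OiPr)4 (0.2 equiv), D-(−)-diisopropyl tartrate (0.25 equiv), t-BuOOH, 4 Å MS, CH2Cl2, −20 °C
Reagents that add atoms: tert-butyl hydroperoxide CC(C)(C)OO
Why: Sharpless asymmetric epoxidation, in which the D-(−)-tartrate catalyst delivers oxygen to the face that makes the future C4 carbinol carbon R, while the iodoalkene, not being allylic to the hydroxyl, is left alone.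

Step 5
Reactants: 7 epoxy alcohol
Product: 8 (2R,5Z)-6-iodo-5-methyl-2-(propan-2-yl)hex-5-ene-1,2-diol
Conditions: i-Bu2AlH (3 equiv), CH2Cl2/hexane, −20 → 0 °C
Reagents that add atoms: none
Why: Regioselective reductive opening of a 2,3-epoxy alcohol, in which the aluminium alkoxide delivers hydride to the less substituted C3, so the C4–O bond and its configuration are kept.

Step 6
Reactants: 8 diol
Product: 9 (2R,5Z)-6-iodo-5-methyl-2-(propan-2-yl)-1,2-bis(triethylsilyloxy)hex-5-ene
Conditions: Et3SiOTf (2.5 equiv), 2,6-lutidine, CH2Cl2, −78 → 0 °C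
Reagents that add atoms: triethylsilyl trifluoromethanesulfonate CC[Si](CC)(CC)OS(=O)(=O)C(F)(F)F
Why: Silyl triflate with a hindered base silylates both the primary and the tertiary hydroxyl; the tertiary ether prevents cyclisation onto the vinyl iodide in step 7 and the primary ether is the handle for step 8.

Step 7
Reactants: 9 bis(silyl ether) iodide; 10 (4-methoxyphenyl)methanol
Product: 11 (2R,5Z)-6-(4-methoxybenzyloxy)-5-methyl-2-(propan-2-yl)-1,2-bis(triethylsilyloxy)hex-5-ene
Conditions: 10 (3 equiv), CuI (10 mol%), 3,4,7,8-tetramethyl-1,10-phenanthroline (20 mol%), Cs2CO3, toluene, 80 °C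
Reagents that add atoms: none
Why: Copper-catalysed Ullmann-type C–O coupling of an alkenyl iodide with a primary alcohol proceeds with retention of alkene geometry, so the Z enol ether (oxygen cis to the chain) should result.

Step 8
Reactants: 11 enol ether
Product: 12 (2R,5Z)-6-(4-methoxybenzyloxy)-5-methyl-2-(propan-2-yl)-2-(triethylsilyloxy)hex-5-enal
Conditions: (COCl)2, DMSO, CH2Cl2, −78 → −40 °C; then Et3N, −78 → 0 °C
Reagents that add atoms: none
Why: Swern conditions oxidise a primary triethylsilyl ether directly to the aldehyde while the tertiary silyl ether survives, and the α-carbon has no hydrogen, so it cannot epimerise.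

Step 9
Reactants: 13 furan-3-carbaldehyde; 12 aldehyde
Product: 15 5-[(1RS,2R,5Z)-1-hydroxy-6-(4-methoxybenzyloxy)-5-methyl-2-(propan-2-yl)-2-(triethylsilyloxy)hex-5-en-1-yl]furan-3-carbaldehyde, via lithiated amino alkoxide 14 (not isolated)
Conditions: morpholine, n-BuLi, THF, −78 °C; 13; s-BuLi, −78 °C; then 12, −78 °C; aq. NH4Cl
Reagents that add atoms: none
Why: In-situ protection of the aldehyde as its lithium morpholide adduct blocks the neighbouring ring position and directs lithiation to the remote α-carbon of the furan, and the furyllithium should add to the hindered aldehyde (directed metalation, then 1,2-addition); the new carbinol centre is not controlled and need not be.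

Step 10
Reactants: 15 hydroxy aldehyde
Product: 16 (1RS,2R,5Z)-1-[4-(hydroxymethyl)furan-2-yl]-6-(4-methoxybenzyloxy)-5-methyl-2-(propan-2-yl)-2-(triethylsilyloxy)hex-5-en-1-ol
Conditions: NaBH4, MeOH, 0 °C
Reagents that add atoms: none
Why: Chemoselective borohydride reduction of the only carbonyl group gives the future C14 hydroxymethyl group.

Step 11
Reactants: 16 silyl ether diol
Product: 17 (1RS,2R,5Z)-1-[4-(hydroxymethyl)furan-2-yl]-6-(4-methoxybenzyloxy)-5-methyl-2-(propan-2-yl)hex-5-ene-1,2-diol
Conditions: n-Bu4NF, THF, 0 °C → rt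
Reagents that add atoms: none
Why: Fluoride cleaves the silyl ether (also if the silyl group has moved to the neighbouring secondary oxygen in step 9) and frees the C4 hydroxyl that steers step 14, while enol ether and furan are inert to fluoride.

Step 12
Reactants: 17 furyl triol
Product: 18 6-hydroxy-5-(hydroxymethyl)-2-[(3R,6Z)-3-hydroxy-7-(4-methoxybenzyloxy)-2,6-dimethylhept-6-en-3-yl]-2H-pyran-3(6H)-one (mixture at pyranone C2 and C6)
Conditions: VO(acac)2 (5 mol%), t-BuOOH (1.3 equiv), CH2Cl2, 0 °C
Reagents that add atoms: tert-butyl hydroperoxide CC(C)(C)OO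
Why: Achmatowicz rearrangement, in which hydroxyl-directed vanadium-catalysed oxidation of the furfuryl alcohol should be far faster than attack on the remote enol ether and the oxidised furan ring-expands to the pyranone hemiacetal; no acid is present, so the tertiary hydroxyl should not close a ketal.

Step 13
Reactants: 18 pyranone hemiacetal
Product: 19 6-acetoxy-5-(acetoxymethyl)-2-[(3R,6Z)-3-hydroxy-7-(4-methoxybenzyloxy)-2,6-dimethylhept-6-en-3-yl]-2H-pyran-3(6H)-one
Conditions: Ac2O (2.5 equiv), pyridine, DMAP (5 mol%), CH2Cl2, −20 → 0 °C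
Reagents that add atoms: acetic anhydride CC(=O)OC(C)=O
Why: Acetylation of the anomeric and primary hydroxyls (the tertiary one is inert under these conditions) installs at once the leaving group for ylide formation and the allylic acetate used in step 15.

Step 14
Reactants: 19 diacetate
Product: 21 14-acetoxy-5α,9α-epoxy-4β-hydroxy-10α-(4-methoxybenzyloxy)dauc-7-en-6-one, via 3-oxidopyrylium betaine 20 (not isolated)
Conditions: DBU (1.5 equiv), CH2Cl2, 0 → 40 °C
Reagents that add atoms: none
Why: DBU removes the proton on the pyranone carbon that carries the side chain (future C5) and acetate leaves from the anomeric carbon (future C9), giving the aromatic 3-oxidopyrylium betaine 20, which adds through its two oxygen-flanked ring carbons to the tethered enol ether in a concerted suprafacial (5+2) cycloaddition that forms C5–C1 and C9–C10 and dearomatises the heterocycle. The closest known reaction type is the intramolecular oxidopyrylium–alkene (5+2) cycloaddition of 6-acetoxy-2H-pyran-3(6H)-ones obtained from furfuryl alcohols. The cyclopentane closes by the C5–C1 bond as a 5-exo closure over the three-atom tether C2–C3–C4, and the seven-membered carbocycle closes by both bonds in the five-carbon plus two-carbon mode, the former pyran oxygen remaining as the 5,9-bridge. The short tether can only span the exo position, which fixes the C1 methyl endo (β) relative to the oxygen bridge at C5 and C9, and suprafacial addition of the Z enol ether puts the C10 oxygen exo, cis to the bridge oxygen on C9. The step needs π-facial selectivity with respect to C4: the free tertiary hydroxyl should hydrogen-bond to the oxido oxygen in a six-membered ring, which locks the C4–C5 rotamer so that the tether reaches one face only and the isopropyl group lies on the ring-oxygen side, exactly the C4/C5/C1 relationship of the target. Regiochemistry is enforced by the tether and agrees with the polarity of the donor alkene (nucleophilic C1 to the ylide carbon next to the oxido carbon).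

Step 15
Reactants: 21 cycloadduct
Product: 23 4β,9α-dihydroxy-10α-(4-methoxybenzyloxy)-5α-dauc-8(14)-en-6-one, via oxa-bridged methylidene ketone 22 (not isolated)
Conditions: SmI2 (4.5 equiv), MeOH (10 equiv), THF, −78 °C
Reagents that add atoms: none
Why: SmI2 carries out two known reductive cleavages in one flask, first the vinylogous elimination of the allylic acetate from the reduced enone with kinetic α-protonation at C7 (giving 22 with the exocyclic alkene) and then cleavage of the C5–O bond α to the ketone, and the resulting C5 samarium enolate should be protonated on the α face, anti to the C1 methyl and C4 hydroxyl and on the side from which the C9 alkoxide has just left, to give the trans ring fusion.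

Step 16
Reactants: 23 β-hydroxy ketone
Product: 24 10α-(4-methoxybenzyloxy)-5α-dauc-8(14)-ene-4β,6α,9α-triol
Conditions: Me4NBH(OAc)3 (5 equiv), MeCN/AcOH (1:1), −25 °C
Reagents that add atoms: none
Why: Evans–Saksena reduction, in which the boron reagent binds the β-oriented C4 hydroxyl and delivers hydride intramolecularly to the β face of the C6 ketone through a six-membered transition state, so the 6α-alcohol should form.

Step 17
Reactants: 24 triol
Product: 25 9α,10α-(4-methoxybenzylidenedioxy)-5α-dauc-8(14)-ene-4β,6α-diol (acetal carbon not controlled)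
Conditions: DDQ (1.2 equiv), 4 Å MS, CH2Cl2, 0 °C
Reagents that add atoms: none
Why: Under anhydrous conditions DDQ oxidises the 4-methoxybenzyl ether at its benzylic carbon and the adjacent cis C9 hydroxyl closes the five-membered 4-methoxybenzylidene acetal, which protects both diol oxygens without an added reagent.

Step 18
Reactants: 25 acetal diol
Product: 26 4β-hydroxy-9α,10α-(4-methoxybenzylidenedioxy)-5α-dauc-8(14)-en-6α-yl 3-methylbutanoate
Conditions: 3-methylbutanoyl chloride, pyridine, DMAP (cat.), CH2Cl2, 0 °C → rt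
Reagents that add atoms: 3-methylbutanoyl chloride CC(C)CC(=O)Cl
Why: DMAP-catalysed acylation takes the only free secondary hydroxyl (C6), since the tertiary C4 hydroxyl does not react under these conditions.

Step 19
Reactants: 26 ester acetal
Product: 27 (1S,4R,5S,6S,9R,10S)-4β,9α,10α-trihydroxy-5α-dauc-8(14)-en-6α-yl 3-methylbutanoate (target; locants in the numbering above)
Conditions: AcOH/THF/H2O (4:1:1), 40 °C
Reagents that add atoms: none
Why: Mild acid hydrolysis of the electron-rich aryl acetal frees the cis-diol, and the ester, the tertiary alcohol and the allylic alcohol should be stable under these conditions.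

**Compound list**

1 | prop-2-yn-1-ol | C#CCO | starting material
2 | alkenylmagnesium chelate, 4-methyl-2,5-dihydro-1,2-oxamagnesole (halide and ether ligands omitted; not isolated) | CC1=C[Mg]OC1 | intermediate
3 | (Z)-3-iodo-2-methylprop-2-en-1-ol | OC/C(C)=C\I | intermediate
4 | (Z)-3-bromo-1-iodo-2-methylprop-1-ene | BrC/C(C)=C\I | intermediate
5 | alkenylmagnesium chelate, 4-(propan-2-yl)-2,5-dihydro-1,2-oxamagnesole (ligands omitted; not isolated) | CC(C)C1=C[Mg]OC1 | intermediate
6 | (2Z,5Z)-6-iodo-5-methyl-2-(propan-2-yl)hexa-2,5-dien-1-ol | OC/C(C(C)C)=C\C/C(C)=C\I | intermediate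
7 | [(2R,3S)-3-[(2Z)-3-iodo-2-methylprop-2-en-1-yl]-2-(propan-2-yl)oxiran-2-yl]methanol | OC[C@@]1(C(C)C)O[C@H]1C/C(C)=C\I | intermediate
8 | (2R,5Z)-6-iodo-5-methyl-2-(propan-2-yl)hex-5-ene-1,2-diol | OC[C@](O)(C(C)C)CC/C(C)=C\I | intermediate
9 | (2R,5Z)-6-iodo-5-methyl-2-(propan-2-yl)-1,2-bis(triethylsilyloxy)hex-5-ene | CC[Si](CC)(CC)OC[C@](O[Si](CC)(CC)CC)(C(C)C)CC/C(C)=C\I | intermediate
10 | (4-methoxyphenyl)methanol | COc1ccc(CO)cc1 | starting material
11 | (2R,5Z)-6-(4-methoxybenzyloxy)-5-methyl-2-(propan-2-yl)-1,2-bis(triethylsilyloxy)hex-5-ene | CC[Si](CC)(CC)OC[C@](O[Si](CC)(CC)CC)(C(C)C)CC/C(C)=C\OCc1ccc(OC)cc1 | intermediate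
12 | (2R,5Z)-6-(4-methoxybenzyloxy)-5-methyl-2-(propan-2-yl)-2-(triethylsilyloxy)hex-5-enal | O=C[C@](O[Si](CC)(CC)CC)(C(C)C)CC/C(C)=C\OCc1ccc(OC)cc1 | intermediate
13 | furan-3-carbaldehyde | O=Cc1ccoc1 | starting material
14 | 5-lithiofuran-3-yl(morpholino)methanolate, lithium salt (not isolated) | [Li]c1cc(C(O[Li])N2CCOCC2)co1 | intermediate
15 | 5-[(1RS,2R,5Z)-1-hydroxy-6-(4-methoxybenzyloxy)-5-methyl-2-(propan-2-yl)-2-(triethylsilyloxy)hex-5-en-1-yl]furan-3-carbaldehyde | O=Cc1coc(C(O)[C@](O[Si](CC)(CC)CC)(C(C)C)CC/C(C)=C\OCc2ccc(OC)cc2)c1 | intermediate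
16 | (1RS,2R,5Z)-1-[4-(hydroxymethyl)furan-2-yl]-6-(4-methoxybenzyloxy)-5-methyl-2-(propan-2-yl)-2-(triethylsilyloxy)hex-5-en-1-ol | OCc1coc(C(O)[C@](O[Si](CC)(CC)CC)(C(C)C)CC/C(C)=C\OCc2ccc(OC)cc2)c1 | intermediate
17 | (1RS,2R,5Z)-1-[4-(hydroxymethyl)furan-2-yl]-6-(4-methoxybenzyloxy)-5-methyl-2-(propan-2-yl)hex-5-ene-1,2-diol | OCc1coc(C(O)[C@](O)(C(C)C)CC/C(C)=C\OCc2ccc(OC)cc2)c1 | intermediate
18 | 6-hydroxy-5-(hydroxymethyl)-2-[(3R,6Z)-3-hydroxy-7-(4-methoxybenzyloxy)-2,6-dimethylhept-6-en-3-yl]-2H-pyran-3(6H)-one | OCC1=CC(=O)C([C@](O)(C(C)C)CC/C(C)=C\OCc2ccc(OC)cc2)OC1O | intermediate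
19 | 6-acetoxy-5-(acetoxymethyl)-2-[(3R,6Z)-3-hydroxy-7-(4-methoxybenzyloxy)-2,6-dimethylhept-6-en-3-yl]-2H-pyran-3(6H)-one | CC(=O)OCC1=CC(=O)C([C@](O)(C(C)C)CC/C(C)=C\OCc2ccc(OC)cc2)OC1OC(C)=O | intermediate
20 | 5-(acetoxymethyl)-2-[(3R,6Z)-3-hydroxy-7-(4-methoxybenzyloxy)-2,6-dimethylhept-6-en-3-yl]pyrylium-3-olate (not isolated) | CC(=O)OCc1cc([O-])c([C@](O)(C(C)C)CC/C(C)=C\OCc2ccc(OC)cc2)[o+]c1 | intermediate
21 | 14-acetoxy-5α,9α-epoxy-4β-hydroxy-10α-(4-methoxybenzyloxy)dauc-7-en-6-one | CC(=O)OCC1=CC(=O)[C@@]32[C@](C)(CC[C@@]2(O)C(C)C)[C@H](OCc4ccc(OC)cc4)[C@@H]1O3 | intermediate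
22 | 5α,9α-epoxy-4β-hydroxy-10α-(4-methoxybenzyloxy)dauc-8(14)-en-6-one (not isolated) | C=C1CC(=O)[C@@]32[C@](C)(CC[C@@]2(O)C(C)C)[C@H](OCc4ccc(OC)cc4)[C@@H]1O3 | intermediate
23 | 4β,9α-dihydroxy-10α-(4-methoxybenzyloxy)-5α-dauc-8(14)-en-6-one | C=C1CC(=O)[C@@H]2[C@](C)(CC[C@@]2(O)C(C)C)[C@H](OCc3ccc(OC)cc3)[C@@H]1O | intermediate
24 | 10α-(4-methoxybenzyloxy)-5α-dauc-8(14)-ene-4β,6α,9α-triol | C=C1C[C@H](O)[C@@H]2[C@](C)(CC[C@@]2(O)C(C)C)[C@H](OCc3ccc(OC)cc3)[C@@H]1O | intermediate
25 | 9α,10α-(4-methoxybenzylidenedioxy)-5α-dauc-8(14)-ene-4β,6α-diol | C=C1C[C@H](O)[C@@H]2[C@](C)(CC[C@@]2(O)C(C)C)[C@H](OC(c4ccc(OC)cc4)O3)[C@@H]13 | intermediate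
26 | 4β-hydroxy-9α,10α-(4-methoxybenzylidenedioxy)-5α-dauc-8(14)-en-6α-yl 3-methylbutanoate | C=C1C[C@H](OC(=O)CC(C)C)[C@@H]2[C@](C)(CC[C@@]2(O)C(C)C)[C@H](OC(c4ccc(OC)cc4)O3)[C@@H]13 | intermediate
27 | (1S,4R,5S,6S,9R,10S)-4β,9α,10α-trihydroxy-5α-dauc-8(14)-en-6α-yl 3-methylbutanoate | C=C1C[C@H](OC(=O)CC(C)C)[C@@H]2[C@](C)(CC[C@@]2(O)C(C)C)[C@H](O)[C@@H]1O | target

**Step count and risks**

Total step count: 19. Longest linear sequence: 19 steps (1 → 27).

The three steps most likely to fail:

1. Step 14. What may go wrong: capture of the anomeric carbon by the free tertiary hydroxyl (ketal formation) in steps 12 to 14 before the ylide forms, dimerisation of the ylide if the crowded cycloaddition is slow, or incomplete hydrogen-bond control of the π-face. The fallback is a silyl-protected series in which the face is controlled by sterics instead. It sets out from 16 and omits the desilylation. Oxidation with VO(acac)2/t-BuOOH should give the silyl-protected pyranone hemiacetal F1, and acetylation its diacetate F2. DBU should then lead through the silyl-protected oxidopyrylium betaine F3 to the silyl-protected cycloadduct F4. SmI2/MeOH should reduce F4 through the silyl-protected bridged methylidene ketone F5 to the silyloxy hydroxy ketone F6. HF·pyridine in THF removes the silyl group, and the route is rejoined at 23.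

2. Step 15. What may go wrong: loss of control over the order and number of electron transfers, that is over-reduction of the β-hydroxy ketone or γ-protonation that brings the double bond back into conjugation; protonation at C5 from the β face is a further risk. The fallback separates the two events into known single steps. Setting out from 21, palladium-catalysed formate hydrogenolysis of the allylic acetate (Pd(OAc)2, n-Bu3P, HCO2NH4, THF, 40 °C; hydride delivered to C7) should give 22 as an isolated compound. SmI2 (2.2 equiv) with MeOH at −78 °C then cleaves only the C5–O bond, and the route is rejoined at 23. This fallback makes no compound outside the list (F0).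

3. Step 12. What may go wrong: competing oxidation of the electron-rich enol ether by the metal peroxide. The fallback changes the oxidation manifold to a dye-sensitised photooxygenation. Setting out from 17, O2 with rose bengal and visible light in MeOH/CH2Cl2 at −78 °C should give the furan endoperoxide F7 by (4+2) addition of singlet oxygen, which reacts much faster with the dialkylfuran than with the enol ether. Reduction with Me2S then gives the pyranone hemiacetal, and the route is rejoined at 18.

**Further compounds**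

F1 | step 14 | 6-hydroxy-5-(hydroxymethyl)-2-[(3R,6Z)-7-(4-methoxybenzyloxy)-2,6-dimethyl-3-(triethylsilyloxy)hept-6-en-3-yl]-2H-pyran-3(6H)-one | OCC1=CC(=O)C([C@](O[Si](CC)(CC)CC)(C(C)C)CC/C(C)=C\OCc2ccc(OC)cc2)OC1O
F2 | step 14 | 6-acetoxy-5-(acetoxymethyl)-2-[(3R,6Z)-7-(4-methoxybenzyloxy)-2,6-dimethyl-3-(triethylsilyloxy)hept-6-en-3-yl]-2H-pyran-3(6H)-one | CC(=O)OCC1=CC(=O)C([C@](O[Si](CC)(CC)CC)(C(C)C)CC/C(C)=C\OCc2ccc(OC)cc2)OC1OC(C)=O
F3 | step 14 | 5-(acetoxymethyl)-2-[(3R,6Z)-7-(4-methoxybenzyloxy)-2,6-dimethyl-3-(triethylsilyloxy)hept-6-en-3-yl]pyrylium-3-olate | CC(=O)OCc1cc([O-])c([C@](O[Si](CC)(CC)CC)(C(C)C)CC/C(C)=C\OCc2ccc(OC)cc2)[o+]c1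
F4 | step 14 | 14-acetoxy-5α,9α-epoxy-10α-(4-methoxybenzyloxy)-4β-(triethylsilyloxy)dauc-7-en-6-one | CC(=O)OCC1=CC(=O)[C@@]32[C@](C)(CC[C@@]2(O[Si](CC)(CC)CC)C(C)C)[C@H](OCc4ccc(OC)cc4)[C@@H]1O3
F5 | step 14 | 5α,9α-epoxy-10α-(4-methoxybenzyloxy)-4β-(triethylsilyloxy)dauc-8(14)-en-6-one | C=C1CC(=O)[C@@]32[C@](C)(CC[C@@]2(O[Si](CC)(CC)CC)C(C)C)[C@H](OCc4ccc(OC)cc4)[C@@H]1O3
F6 | step 14 | 9α-hydroxy-10α-(4-methoxybenzyloxy)-4β-(triethylsilyloxy)-5α-dauc-8(14)-en-6-one | C=C1CC(=O)[C@@H]2[C@](C)(CC[C@@]2(O[Si](CC)(CC)CC)C(C)C)[C@H](OCc3ccc(OC)cc3)[C@@H]1O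
F0 | step 15 | none | none
F7 | step 12 | furan endoperoxide of 17 (2,3,7-trioxabicyclo[2.2.1]hept-5-ene carrying the hydroxymethyl group on C5 and the diol side chain on C1) | OCC1=CC2(C(O)[C@](O)(C(C)C)CC/C(C)=C\OCc3ccc(OC)cc3)OOC1O2
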